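We choose to follow one catalyst molecule through the east flask and to count the substrate it has to turn against the turns it gets in the time given.

| setting | south | south-east | north | north-east | east |
|---|---|---|---|---|---|
| substrate | 0.100 M | 0.0500 M | 0.100 M | 0.100 M | 0.0330 M |
| partner | 0.200 M | 0.150 M | 0.200 M | 0.400 M | 0.200 M |
| catalyst | 0.00200 M | 0.00200 M | 0.00600 M | 0.00200 M | 0.00100 M |
| time |  |  |  |  | 4.4 min |

| south run: time / min | south run: [product] / M | south-east run: time / min | south-east run: [product] / M | north run: time / min | north run: [product] / M | north-east run: time / min | north-east run: [product] / M |
|---|---|---|---|---|---|---|---|
| 0.88 | 0.0075 | 0.88 | 0.0054 | 0.88 | 0.0221 | 0.88 | 0.0130 |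
| 1.8 | 0.0182 | 1.8 | 0.0136 | 1.8 | 0.0515 | 1.8 | 0.0302 |
| 2.6 | 0.0273 | 2.6 | 0.0202 | 2.6 | 0.0720 | 2.6 | 0.0445 |
| 3.5 | 0.0383 | 3.5 | 0.0274 | 3.5 | 0.0894 | 3.5 | 0.0594 |
| 4.4 | 0.0472 | 4.4 | 0.0335 | 4.4 | 0.0975 | 4.4 | 0.0731 |

(standard deviation of a reading: 3 × 10⁻⁴ M)

- Overall: substrate + partner -> product, with catalyst as catalyst.
- Constant volume, constant temperature.
- Readings of a species count what is bound in complexes too.
- An order is taken over about fifteen percent of the charge, up and down.

1. the exponent of [partner] in the starting rate at the charge of the south run (at the point where two percent of the substrate have become product)
2. the exponent of [substrate] in the starting rate at the charge of the south run (at the point where two percent of the substrate have become product) (one fixed amount of product, the same in the runs compared)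
3. the south-east run starts with 0.0500 M less of substrate and of partner than the south run, and with no product. Compared where both hold the same amount of substrate, once fifteen percent of what the south-east run was charged with has turned into product, is the south-east run faster, slower or alike (within a tenth)?
4. product in the east run at 4.4 min, as a share of the substrate charged

Call the load of a flask its charged substrate per charged catalyst. The load is 33.0 in the east flask and 25.0 in the south-east flask, the simulated run that looks nearly the same. Substrate is the limiting reagent in both, since the east flask holds more partner than substrate, as does the south-east flask. In 4.4 min the south-east run made 16.8 turns per catalyst (a turnover number), which is 67.0% of its load.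

The east flask has the heavier load, but it also holds more partner. Taking its conversion as that of the south-east run, the straight mean of partner is 0.189 M in the east run against 0.133 M in the south-east run. Doubling the partner from the south run to the north-east run raised the product made between 1.8 min and 4.4 min by a factor of 1.48, which reads as an order of 0.565.

So our reckoning gives a catalyst in the east flask 1.22 times the south-east count, or 20.4 turns. Dividing by the time gives the pace, the turns per charged catalyst per minute with the starting lag included, 4.64 min⁻¹ at partner near the east charge. The share is then 61.8%. This is less than the south-east share, because the load grew by a factor of 1.32 and the count by a smaller one. We make no correction for the lower substrate of the east flask.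

The forecast, which notes that “The early points in every run lag”, gives 0.7 for the partner exponent, 0.13 for the substrate exponent, alike for the comparison, and 52% for the east run, below our share.

The east run gives 59.8%; the partner exponent comes to 0.62, the substrate exponent to 0.061, and the south-east run, held against the south run at equal substrate, is alike.

    active catalyst + substrate ⇌ catalyst-substrate complex, settled at all times (113.0 L mol⁻¹)
    catalyst-substrate complex + partner → product + active catalyst (93.60 L mol⁻¹ min⁻¹)
    catalyst + partner → active catalyst + partner (42.96 L mol⁻¹ min⁻¹)
    2 partner ⇌ idle reagent dimer, settled at all times (10.80 L mol⁻¹)

That is 19.7 turns per catalyst, a pace of 4.49 min⁻¹ against our 4.64 min⁻¹, and the best power-law order in catalyst over all runs is 0.96. The north run has a load of 16.7, so a quarter of its charge takes 4.17 turns. At our pace that is 0.900 min, and the north run stood there at 0.974 min.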